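Readings and results stem from a simulated flask with made-up constants; scatter was added.

Target in the oak run accounted for the substrate that had gone: at 30.0 min it read 56.5 % beside 43.4 % of substrate, together 99.9 %.

| setting | oak | maple | elm | zeta | epsilon |
|---|---|---|---|---|---|
| substrate | 0.40 M | 0.40 M | 0.40 M | 0.40 M | 0.40 M |
| reagent | 0.78 equiv | 0.87 equiv | 0.96 equiv | 0.700 equiv | 1.00 equiv |
| free catalyst | 0.35 mol% | 0.35 mol% | 0.35 mol% | 0.35 mol% | 0.35 mol% |
| remark | run made earlier | run made earlier | run made earlier |  |  |
| time |  |  |  | 1.0 h | 1.0 h |

- oak (time / min: target / %, substrate / %): 2.50: 5.6, 94.0; 6.00: 13.0, 84.6; 12.0: 27.2, 72.6; 30.0: 56.5, 43.4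
- maple (time / min: target / %, substrate / %): 8.00: 19.4, 81.2; 15.0: 34.0, 65.9; 25.0: 52.5, 48.6; 30.0: 59.7, 40.5
- elm (time / min: target / %, substrate / %): 4.00: 9.9, 89.9; 10.0: 23.5, 75.5; 20.0: 44.8, 55.5; 30.0: 60.9, 37.9

(each reading ± 0.5 percentage points)



1. which of the two ends with the higher amount of target, in percent of the substrate charged ("neither" if they lie within 2 percentage points) (zeta / epsilon / neither)
2. target at the end, in percent of the substrate charged, zeta
3. target at the end, in percent of the substrate charged, epsilon

No run measured the reagent, so I assumed one reagent used per target formed and wrote its balance: reagent left equals reagent charged minus target, both counted in equivalents of substrate. Under that assumption the reagent left cannot go below zero, which caps the target. For zeta the cap is 70.0 %, and I call it the ceiling, the smaller charge in percent of the substrate charged. Reagent is then the limiting reagent in zeta, while epsilon's ceiling is 100 %.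

A second way ignores the reagent and reads a clock: let the substrate fall by one constant factor in equal times. The asked time is twice the last reading, so the fraction left is the square of the last one. Oak, with the lowest charge, gives zeta 81.2 %, and elm, with the highest, gives epsilon 85.6 %.

For epsilon the clock stands below the ceiling, so it asks for no reagent beyond the charge, and I kept 85.6 %. For zeta the two part: the clock stands above the ceiling and spends reagent that was never charged, so the clock is the one that cheats. Run at oak's pace, the clock reaches zeta's ceiling at 43.3 min, before the asked 1.0 h, so I put zeta just under 70.0 %. That leaves epsilon higher in my reckoning by about 16 percentage points, against a margin of 2 points.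

The forecast named epsilon, with 68 % for zeta and 85 % for epsilon, holding that “zeta runs into its reagent limit”. The flask gave 68.6 % in zeta and 87.2 % in epsilon, so epsilon ended higher.

    catalyst intermediate A ⇌ catalyst intermediate B (K = 0.520, k = 240 min⁻¹)
    substrate + catalyst intermediate B → catalyst intermediate C (k = 310 M⁻¹ min⁻¹)
    catalyst intermediate C → free catalyst + target (k = 11.0 min⁻¹)
    reagent → decomposition product (k = 1.20 × 10⁻⁵ min⁻¹)
    reagent + free catalyst ⇌ catalyst intermediate A (K = 4.80 M⁻¹, k = 290 M⁻¹ min⁻¹)
    2 catalyst intermediate B → spent catalyst (k = 6.50 M⁻¹ min⁻¹)

Zeta ended 1.4 points under its ceiling of 70.0 %, and the 2.0 % of its reagent charge still there, unbound, at 1.00 h comes to 1.4 points of the substrate charged. A neighbour of zeta with 1.80 equiv of reagent has a ceiling of 100 %, the substrate charge now being the smaller. Its target of 96.8 % at 1.0 h, put into the balance, leaves 46.2 % of that flask's reagent charge, and that flask held 46 % of it, beside 3.2 % of its substrate.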